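The earlier runs and the new flask were generated by integration with constants of no real substance; noise was put on by code.

Watch the partner.

in all of them: left-handed substrate 18 mM; right-handed substrate 18 mM
- green: partner 36 mM; temperature 110 °C; the very flask that is asked about, followed so far
- red: partner 72 mM; temperature 95 °C; run made earlier
- flask: partner 36.0 mM; temperature 110 °C; time 2.5 h

| run | time / min | left-handed product / % | left-handed substrate / % |
|---|---|---|---|
| green | 15.0 | 25 | 13 |
| green | 30.0 | 32 | 9 |
| green | 50.0 | 29 | 12 |
| green | 60.0 | 34 | 11 |
| green | 80.0 | 37 | 10 |
| green | 90.0 | 36 | 7 |
| green | 120 | 38 | 5 |
| red | 2.00 | 11 | 37 |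
| red | 5.00 | 20 | 28 |
| red | 8.00 | 24 | 21 |
| red | 12.0 | 33 | 19 |
| red | 20.0 | 34 | 7 |
| red | 25.0 | 33 | 8 |
| red | 30.0 | 37 | 4 |

(readings scatter by 2 percentage points)

- south-west: at 2.5 h take out 90% of the left-handed product then present, then wait 5.0 h
- south-east: change nothing and wait 5.0 h more
- west: at 2.5 h raise the temperature by 15 K, then wait 5.0 h
- north-west: at 2.5 h add partner, 100% of the amount charged, then wait 5.0 h

1. left-handed product, in percent of the left-handed substrate and right-handed substrate together first charged, at 2.5 h
2. which option adds most left-handed product ("none" when 2 percentage points or less is all one gets) (south-west / south-east / west / north-west / none)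
3. left-handed product present, with what was taken out counted in, in percent of the left-handed substrate and right-handed substrate together first charged, after west
4. left-handed product present, with what was taken out counted in, in percent of the left-handed substrate and right-handed substrate together first charged, after north-west

- partner is single-handed; left-handed substrate and right-handed substrate are mirror images of each other, charged as a racemate, each of them at the stated concentration
- left-handed product taken out counts as made
- additions bring no volume worth counting
- the handed part of partner does not stay in what it makes, so the products of the two hands are mirror images too

Green's partner, 36 mM, matches its two substrates together, 36.0 mM. Green's left-handed product creeps by 1 percentage point from 80.0 min to 120 min, under the scatter of 2 points, while left-handed substrate still reads 5%. The left-hand share of the charge is 50.0%; the gap g is that share minus both readings.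

| time | left-handed product | left-handed substrate | g |
|---|---|---|---|
| 15.0 min | 25% | 13% | 12 points |
| 60.0 min | 34% | 11% | 5 points |
| 120 min | 38% | 5% | 7 points |

The gap reads lower late than early, so, with that scatter as a caution, this reckoning treats it as a store rather than a loss. Treating the last stretch as a small correction, the creep carried to 2.5 h gives 38.8%. The left-hand share minus that is 11 points: this is the reserve W, the left-hand material not yet turned into left-handed product.

Turned round, fresh partner would be useless if W were 2 points or less; a dose short of the demand of both hands, 22 points, would merely gain less. This flask stands far from that: W exceeds the margin, and the dose equals 100% of the charge, above that demand. So north-west should gain about W, and west stay within about 2 points of 38.8%.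

The forecast gave 38.5%, north-west, 40.5% after west and 42% after north-west, the last below this reckoning, in its words “Fresh partner collects nearly all of it.”

The simulation gives 39.1%, north-west, 40.1% after west and 51.1% after north-west.

    partner + left-handed substrate → left-handed product (k = 3.37 /M/min, Ea = 53.0 kJ/mol)
    partner + right-handed substrate → right-handed product (k = 1.93 /M/min, Ea = 89.0 kJ/mol)
    left-handed substrate ⇌ achiral form (K = 1.70, k = 0.0925 /min, Ea = 107 kJ/mol, ΔH = −48.0 kJ/mol)
    right-handed substrate ⇌ achiral form (K = 1.70, k = 0.0925 /min, Ea = 107 kJ/mol, ΔH = −48.0 kJ/mol)
    achiral form → waste (k = 0.00447 /min, Ea = 127 kJ/mol)
    2 partner → homo dimer (k = 0.690 /M/min, Ea = 55.0 kJ/mol)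
    (constants at 110 °C)

In this flask north-west adds 12 points against W of 11 points. At 150 min partner, the limiting reagent, stands at 1.92% of its charge, while achiral form holds 11.1%. Right-handed substrate and achiral form relax with a half-life of 4.72 min, shorter than the 20 min of right-handed substrate passing to right-handed product at 7.84 min. A flask given three times the dose, further above the demand of 22 points, gains 13 points.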